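**Overview**
- Enabling feature: C2 of the five-membered indolin-3-one ring is a fully substituted carbon bonded to the ring nitrogen. It holds two indistinguishable indol-3-yl groups and sits next to the C3 carbonyl. Such an α-amino ketone maps back onto an α-hydroxy imine, a 3-hydroxy-3H-indole with one indol-3-yl on C2 and the other on C3.
- Cuts, in retrosynthetic order: the two outer N–H bonds (masked as N-Ts); one C2–C3' bond, the indolyl going back to C3 (1,2-shift); the C3–O bond; N–C2 and C3–C3a of the central ring (Larock); the two C(sp)–C3' bonds of a symmetrical alkyne (Sonogashira).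
- Forward: both outer indole bicycles come intact from indole and are joined through an ethyne bridge in two couplings. The central five-membered nitrogen ring is the only ring made (step 5). Oxidation and the shift then only redistribute its substituents.
- Stereochemistry: the target is achiral. The only stereocentre of the route, C3 of the hydroxyindolenine, is formed racemic and is erased in the shift.

Key step: step 7

Assumption: the target SMILES contains no stereocentre because C2 bears two identical groups, so there is no enantiomer to select and the achiral compound is made as drawn.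

**Step 1**
Reactants: 1 indole
Product: 2 3-iodo-1H-indole
Conditions: I2 (1.05 equiv), KOH (2.5 equiv), DMF, rt, dark; crude product used at once
Reagents that add atoms: iodine, II
Why: Electrophilic aromatic iodination of the base-activated indole takes place at its most nucleophilic carbon, C3, and the light- and acid-sensitive product is carried on without storage.

**Step 2**
Reactants: 2 3-iodo-1H-indole
Product: 3 3-iodo-1-tosylindole
Conditions: NaH (1.2 equiv), TsCl (1.1 equiv), THF, 0 °C to rt
Reagents that add atoms: 4-toluenesulfonyl chloride, Cc1ccc(cc1)S(=O)(=O)Cl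
Why: N-Sulfonylation of the sodium indolide is routine, stabilises the iodide for cross-coupling and lowers the π-nucleophilicity of what become the two outer indoles.

**Step 3**
Reactants: 3 3-iodo-1-tosylindole; 4 trimethylsilylacetylene
Product: 5 1-tosyl-3-(trimethylsilylethynyl)indole
Conditions: PdCl2(PPh3)2 (2 mol%), CuI (4 mol%), Et3N, THF, rt, degassed
Reagents that add atoms: none
Why: Sonogashira coupling of an electron-poor heteroaryl iodide with a terminal alkyne runs at room temperature, and the silyl cap rules out double coupling at this stage.

**Step 4**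
Reactants: 5 1-tosyl-3-(trimethylsilylethynyl)indole; 3 3-iodo-1-tosylindole
Product: 7 1,2-bis(1-tosylindol-3-yl)ethyne, via 3-ethynyl-1-tosylindole 6 (not isolated)
Conditions: PdCl2(PPh3)2 (3 mol%), CuI (5 mol%), TBAF (1.1 equiv, 1 M in THF, slow addition), Et3N, THF, rt, degassed
Reagents that add atoms: none
Why: In this one-pot desilylation–Sonogashira coupling, fluoride releases alkyne 6 slowly beside the Pd/Cu catalyst and a second portion of 3, so the free alkyne stays dilute and Glaser dimerisation is held back, while N-tosylindoles need hot fluoride for cleavage and should persist at room temperature.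

**Step 5**
Reactants: 7 1,2-bis(1-tosylindol-3-yl)ethyne; 8 2-iodoaniline (1.3 equiv)
Product: 9 2,3-bis(1-tosylindol-3-yl)-1H-indole
Conditions: Pd(OAc)2 (5 mol%), PPh3 (10 mol%), LiCl (1 equiv), Na2CO3 (3 equiv), DMF, 100 °C
Reagents that add atoms: none
Why: In the Larock heteroannulation, oxidative addition into C–I, syn-carbopalladation of the alkyne and C–N reductive elimination close the central pyrrole ring, and the symmetry of 7 allows only one regioisomer.

**Step 6**
Reactants: 9 2,3-bis(1-tosylindol-3-yl)-1H-indole
Product: 10 racemic 3-hydroxy-2,3-bis(1-tosylindol-3-yl)-3H-indole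
Conditions: dimethyldioxirane (1.05 equiv, acetone solution), CH2Cl2, −78 to −20 °C
Reagents that add atoms: dimethyldioxirane, CC1(C)OO1
Why: Oxidative dearomatisation of a 2,3-disubstituted indole by electrophilic oxygen transfer to the enamine-like C3 of the only N–H indole, followed by collapse to the C2=N imine, should give the hydroxyindolenine; the sulfonylated outer indoles are much poorer nucleophiles, the medium stays neutral, and the new C3 centre forms racemic because nothing differentiates the two faces.

**Step 7**
Reactants: 10 racemic 3-hydroxy-2,3-bis(1-tosylindol-3-yl)-3H-indole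
Product: 11 2,2-bis(1-tosylindol-3-yl)indolin-3-one
Conditions: KOt-Bu (1.2 equiv), anhydrous THF, 0 °C to rt; then AcOH (1.2 equiv)
Reagents that add atoms: none
Why: tert-Butoxide removes the proton of the tertiary C3–OH, and as the C3–O bond becomes the carbonyl the C3 indol-3-yl group moves with its bonding electron pair onto the electrophilic imine carbon C2 through a bridged, phenonium-like transition state, after which AcOH protonates the anilide nitrogen. The closest known reaction type is the α-iminol (acyloin-type, pseudo-indoxyl) rearrangement of 3-hydroxy-3H-indoles, in which alkyl and aryl groups are known to travel from C3 to C2 under base. No ring closes, so no mode of closure applies, and no stereocentre is created, because the new quaternary C2 carries two identical groups and the racemic C3 centre becomes the planar ketone carbon. The selectivity required is C3-to-C2 migration (indoxyl) rather than C2-to-C3 migration (3,3-disubstituted oxindole); aprotic base secures it by pushing from the alkoxide and offering no way to hydrate C2 or ionise C3, and the only other carbon substituent on C3, the ring-fusion carbon C3a, cannot migrate without contracting the ring. The sulfonyl groups stop the outer indole nitrogens from expelling the C3 oxygen as a 3-alkylidene-3H-indole, and hindered tert-butoxide in THF should not attack sulfur. The conjugated 2-aminoaryl ketone (vinylogous amide) and its stabilised anion supply the driving force.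

**Step 8**
Reactants: 11 2,2-bis(1-tosylindol-3-yl)indolin-3-one
Product: 12 2,2-bis(3'-indolyl)indoxyl
Conditions: Cs2CO3 (6 equiv), THF/MeOH 2:1, rt to 50 °C
Reagents that add atoms: none
Why: In this nucleophilic N-desulfonylation of N-tosylindoles, carbonate-generated methoxide attacks sulfur and releases the indolide leaving group, while the vinylogous-amide ketone and the fully substituted C2, which has no α-hydrogen, are not affected by mild base.

**Compound list**
1 | indole | c1ccc2[nH]ccc2c1 | starting material
2 | 3-iodo-1H-indole | Ic1c[nH]c2ccccc12 | intermediate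
3 | 3-iodo-1-tosylindole | Cc1ccc(cc1)S(=O)(=O)n1cc(I)c2ccccc12 | intermediate
4 | trimethylsilylacetylene | C#C[Si](C)(C)C | starting material
5 | 1-tosyl-3-(trimethylsilylethynyl)indole | Cc1ccc(cc1)S(=O)(=O)n1cc(C#C[Si](C)(C)C)c2ccccc12 | intermediate
6 | 3-ethynyl-1-tosylindole (not isolated) | Cc1ccc(cc1)S(=O)(=O)n1cc(C#C)c2ccccc12 | intermediate
7 | 1,2-bis(1-tosylindol-3-yl)ethyne | Cc1ccc(cc1)S(=O)(=O)n1cc(C#Cc2cn(S(=O)(=O)c3ccc(C)cc3)c3ccccc23)c2ccccc12 | intermediate
8 | 2-iodoaniline | Nc1ccccc1I | starting material
9 | 2,3-bis(1-tosylindol-3-yl)-1H-indole | Cc1ccc(cc1)S(=O)(=O)n1cc(-c2[nH]c3ccccc3c2-c2cn(S(=O)(=O)c3ccc(C)cc3)c3ccccc23)c2ccccc12 | intermediate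
10 | 3-hydroxy-2,3-bis(1-tosylindol-3-yl)-3H-indole (racemic at C3) | Cc1ccc(cc1)S(=O)(=O)n1cc(c2ccccc12)C1(O)C(=Nc2ccccc12)c1cn(S(=O)(=O)c2ccc(C)cc2)c2ccccc12 | intermediate
11 | 2,2-bis(1-tosylindol-3-yl)indolin-3-one | Cc1ccc(cc1)S(=O)(=O)n1cc(c2ccccc12)C1(Nc2ccccc2C1=O)c1cn(S(=O)(=O)c2ccc(C)cc2)c2ccccc12 | intermediate
12 | 2,2-bis(3'-indolyl)indoxyl (achiral) | O=C1c2ccccc2NC1(c1c[nH]c2ccccc12)c1c[nH]c2ccccc12 | target

**Step count**
Total step count: 8.
Longest linear sequence: 8 steps, from indole 1 through 2, 3, 5, 7, 9, 10 and 11 to 12. Iodide 3 is used in both step 3 and step 4.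

**Steps most likely to fail**

Step 7. The sulfonyl group lowers the migratory aptitude of the indolyl, so the shift may be slow. Base attack on sulfur, followed by expulsion of the C3 oxygen, could then compete.

The fallback gives up the 1,2-shift and forms both C2–C3' bonds by aza-Friedel–Crafts additions. It sets out from indole 1 and comes back at the target 12.
- Aerobic oxidation of 1 (O2, catalytic TEMPO, a carboxylic acid additive, MeCN, 40–60 °C) should turn one indole into 3H-indol-3-one F1.
- The C=N carbon of F1 is attacked by C3 of a second indole to give racemic 2-(1H-indol-3-yl)indolin-3-one F2.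
- Dehydrogenation in the same medium gives 2-(1H-indol-3-yl)-3H-indol-3-one F3.
- C2 of F3 takes up a third indole to give 12.

Step 6. Oxygen transfer may be sluggish because C2 and C3 carry two electron-poor heteroaryl groups. Further oxidation at the imine nitrogen, or oxidative cleavage of the C2–C3 bond, could then intrude.

The fallback replaces the oxygen-atom donor by an ene-type photooxygenation. It sets out from 9 and comes back at 10.
- Singlet oxygen (O2, catalytic tetraphenylporphyrin, visible light, CH2Cl2, −78 °C) should leave N-sulfonylindoles untouched and give racemic 3-hydroperoxy-2,3-bis(1-tosylindol-3-yl)-3H-indole F4.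
- F4 is reduced in the cold with dimethyl sulfide to 10.

Step 5. Carbopalladation of the hindered, electron-poor diheteroaryl alkyne may be slow. That would allow catalyst decay, reduction of the aryl iodide or multiple alkyne insertion.

The fallback builds the ring from a preformed 2-alkynylaniline. It sets out from 5 and 8 and comes back at 9.
- The fluoride-triggered Sonogashira conditions of step 4 should join 5 and 8 to give 2-[(1-tosylindol-3-yl)ethynyl]aniline F5.
- Trifluoroacetic anhydride and pyridine in CH2Cl2 at 0 °C convert F5 into 2,2,2-trifluoro-N-{2-[(1-tosylindol-3-yl)ethynyl]phenyl}acetamide F6.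
- A Cacchi aminopalladation–reductive elimination of F6 with iodide 3 (Pd(PPh3)4, K2CO3, MeCN, 50 °C) closes the ring by 5-endo-dig attack of the amide nitrogen on the palladium-activated alkyne and installs the second indolyl at C3.
- The labile N-trifluoroacetyl group is lost under the carbonate conditions and aqueous work-up, giving 9.

**Further compounds**
F1 | step 7 | 3H-indol-3-one | O=C1C=Nc2ccccc12
F2 | step 7 | 2-(1H-indol-3-yl)indolin-3-one (racemic) | O=C1c2ccccc2NC1c1c[nH]c2ccccc12
F3 | step 7 | 2-(1H-indol-3-yl)-3H-indol-3-one | O=C1c2ccccc2N=C1c1c[nH]c2ccccc12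
F4 | step 6 | 3-hydroperoxy-2,3-bis(1-tosylindol-3-yl)-3H-indole (racemic) | Cc1ccc(cc1)S(=O)(=O)n1cc(c2ccccc12)C1(OO)C(=Nc2ccccc12)c1cn(S(=O)(=O)c2ccc(C)cc2)c2ccccc12
F5 | step 5 | 2-[(1-tosylindol-3-yl)ethynyl]aniline | Nc1ccccc1C#Cc1cn(S(=O)(=O)c2ccc(C)cc2)c2ccccc12
F6 | step 5 | 2,2,2-trifluoro-N-{2-[(1-tosylindol-3-yl)ethynyl]phenyl}acetamide | O=C(Nc1ccccc1C#Cc1cn(S(=O)(=O)c2ccc(C)cc2)c2ccccc12)C(F)(F)F
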